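The target is formally the Markovnikov ether dimer of (S)-auraptenol. The route rests on the C8–CH2 bond of the isopropenyl-bearing half. Both carbons are natural donors: C8 of the benzo ring lies between the methoxy-bearing C7 and the O1-bearing C8a, and the CH2 is β to the ether oxygen. Both are therefore used as halides, and a nickel-catalysed reductive cross-electrophile coupling joins 8-iodo-7-methoxycoumarin to a primary bromide that already carries the second coumarin, both stereocentres, the free hydroxyl and the isopropenyl group. This bromide arises from BF3-catalysed opening of (S)-meranzin at its tertiary carbon by an enantioenriched bromohydrin.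

Key step: step 7

Assumption: umbelliferone, osthol, 3-methylbut-3-en-2-one and the L-fructose-derived (ent-)Shi ketone are taken as commercially available.

Step 1
Reactants: 1 umbelliferone (7-hydroxy-2H-chromen-2-one)
Product: 2 7-hydroxy-8-iodo-2H-chromen-2-one
Conditions: I2, KI, 20% aq. NH3, rt; then dil. H2SO4
Reagents that add atoms: iodine, II
Why: Electrophilic aromatic iodination of the phenoxide, directed to C8, the position ortho to the 7-oxygen and flanked by the O1-bearing C8a, which is the most nucleophilic ring carbon of umbelliferone under these basic conditions.

Step 2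
Reactants: 2 7-hydroxy-8-iodo-2H-chromen-2-one
Product: 3 8-iodo-7-methoxy-2H-chromen-2-one
Conditions: MeI, K2CO3, acetone, reflux
Reagents that add atoms: iodomethane, CI
Why: Williamson ether synthesis, in which the phenoxide formed with carbonate is methylated at oxygen by iodomethane while the aryl iodide and the lactone are inert.

Step 3
Reactants: 4 osthol (7-methoxy-8-(3-methylbut-2-en-1-yl)-2H-chromen-2-one)
Product: 5 (S)-meranzin (8-{[(2S)-3,3-dimethyloxiran-2-yl]methyl}-7-methoxy-2H-chromen-2-one)
Conditions: ent-Shi ketone (L-fructose-derived, 30 mol%), Oxone, K2CO3, Bu4NHSO4, MeCN–dimethoxymethane / aq. Na2B4O7–EDTA buffer, 0 °C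
Reagents that add atoms: Oxone (potassium peroxymonosulfate), [K+].[O-]S(=O)(=O)OO
Why: Shi asymmetric epoxidation, in which the chiral dioxirane attacks only the electron-rich trisubstituted prenyl alkene (not the electron-poor C3=C4 bond of the pyranone) through a spiro transition state, and because the D-fructose-derived ketone turns olefins of the type RCH2–CH=CMe2 into (R)-epoxides, its L-enantiomer should give the (S)-epoxide.

Step 4
Reactants: 6 3-methylbut-3-en-2-one
Product: 8 1-bromo-3-methylbut-3-en-2-one, via silyl dienol ether 7 (not isolated)
Conditions: TMSOTf, Et3N, CH2Cl2, 0 °C; then NBS, THF, −78 → 0 °C; used without storage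
Reagents that add atoms: N-bromosuccinimide, O=C1CCC(=O)N1Br; trimethylsilyl trifluoromethanesulfonate, C[Si](C)(C)OS(=O)(=O)C(F)(F)F (its silyl group is present in 7 only)
Why: Soft enolisation to the 2-silyloxy diene followed by electrophilic α-bromination with NBS, where the methyl group is the only enolisable position of 6 and the silyl enol ether reacts at its terminal CH2 carbon, so bromine enters at C1 without addition to the isopropenyl double bond.

Step 5
Reactants: 8 1-bromo-3-methylbut-3-en-2-one
Product: 9 (R)-1-bromo-3-methylbut-3-en-2-ol
Conditions: (R)-Me-CBS oxazaborolidine (20 mol%), catecholborane, toluene, −78 °C; MeOH quench, pH 7 work-up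
Reagents that add atoms: none
Why: Corey–Bakshi–Shibata reduction, in which the α-branched isopropenyl group acts as the larger and the bromomethyl group as the smaller flank, so the (R)-catalyst should give the (R)-bromohydrin (the spatial analogue of (S)-1-phenylethanol from acetophenone, the descriptor changing because CH2Br outranks isopropenyl), while catecholborane at −78 °C reduces the C=O bond 1,2 without hydroborating the alkene or touching the C–Br bond.

Step 6
Reactants: 5 (S)-meranzin; 9 (R)-1-bromo-3-methylbut-3-en-2-ol
Product: 10 8-[(2S)-3-{[(2R)-1-bromo-3-methylbut-3-en-2-yl]oxy}-2-hydroxy-3-methylbutyl]-7-methoxy-2H-chromen-2-one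
Conditions: BF3·OEt2 (cat.), bromohydrin in fourfold excess (surplus recovered unchanged), CH2Cl2, −40 → −15 °C; Et3N quench
Reagents that add atoms: none
Why: Lewis-acid-catalysed alcoholysis of a trisubstituted epoxide, a pure addition in which every atom of the epoxide and of the bromohydrin ends up in the product: the BF3-bound oxirane opens at the cation-stabilising tertiary carbon, so the secondary C–O bond and its (S) configuration are retained, β-halo alcohols being established nucleophiles in this reaction type and the excess of the bromohydrin competing with the 1,2-hydride shift.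

Step 7
Reactants: 10 8-[(2S)-3-{[(2R)-1-bromo-3-methylbut-3-en-2-yl]oxy}-2-hydroxy-3-methylbutyl]-7-methoxy-2H-chromen-2-one; 3 8-iodo-7-methoxy-2H-chromen-2-one
Product: 11 8-[(2S)-2-hydroxy-3-{[(2S)-1-(7-methoxy-2-oxo-2H-chromen-8-yl)-3-methylbut-3-en-2-yl]oxy}-3-methylbutyl]-7-methoxy-2H-chromen-2-one (target)
Conditions: NiI2·xH2O (10 mol%), 4,4′-di-tert-butyl-2,2′-bipyridine (10 mol%), pyridine (10 mol%), Mn powder (2 equiv), aryl iodide in 1.5-fold excess, DMPU, 60 °C
Reagents that add atoms: none
Why: Nickel-catalysed reductive cross-electrophile coupling of an aryl halide with a primary alkyl halide: Ni(0)(dtbbpy) adds oxidatively to the C8–I bond of 3, a Ni(I) species abstracts bromine from 10 to give the primary radical at the CH2 β to the ether oxygen, this radical is captured by the aryl–Ni(II) complex, and the resulting Ni(III) species forms the C8–CH2 bond by reductive elimination, manganese returning nickel to its low-valent state. The step unites two carbons that are both natural donors, C8 between the oxygenated C7 and C8a (selectively iodinated in step 1) and the carbon β to the ether oxygen, by using both as halides. No ring is closed and no stereocentre is formed; both existing stereocentres are spectators, because the radical sits on the CH2 and no bond at the neighbouring carbon is broken. Cross-selectivity is needed and should come from the two different activation modes (two-electron oxidative addition for C(sp2)–I, halogen-atom abstraction for C(sp3)–Br), helped by the excess of 3. Manganese in place of zinc avoids an alkylzinc species that would expel the β-alkoxide, reductive elimination from Ni(III) should be faster than β-alkoxy elimination, and the free hydroxyl, both lactones and the 1,1-disubstituted alkene are tolerated by this reaction type. The main danger, 3-exo attack of the radical on the isopropenyl group (1,2-vinyl shift) or 1,5-hydrogen transfer from the carbinol C–H, is unimolecular and slow for a primary homoallylic radical, so the nickel loading and a concentrated solution should let capture win.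

Compound list
1 | umbelliferone (7-hydroxy-2H-chromen-2-one) | Oc1ccc2ccc(=O)oc2c1 | starting material
2 | 7-hydroxy-8-iodo-2H-chromen-2-one | Oc1ccc2ccc(=O)oc2c1I | intermediate
3 | 8-iodo-7-methoxy-2H-chromen-2-one | COc1ccc2ccc(=O)oc2c1I | intermediate
4 | osthol (7-methoxy-8-(3-methylbut-2-en-1-yl)-2H-chromen-2-one) | COc1ccc2ccc(=O)oc2c1CC=C(C)C | starting material
5 | (S)-meranzin (8-{[(2S)-3,3-dimethyloxiran-2-yl]methyl}-7-methoxy-2H-chromen-2-one) | CC1(C)O[C@H]1Cc1c(OC)ccc2ccc(=O)oc12 | intermediate
6 | 3-methylbut-3-en-2-one | CC(=O)C(C)=C | starting material
7 | 3-methyl-2-(trimethylsilyloxy)buta-1,3-diene (silyl dienol ether, not isolated) | C=C(O[Si](C)(C)C)C(C)=C | intermediate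
8 | 1-bromo-3-methylbut-3-en-2-one | C=C(C)C(=O)CBr | intermediate
9 | (R)-1-bromo-3-methylbut-3-en-2-ol | C=C(C)[C@H](CBr)O | intermediate
10 | 8-[(2S)-3-{[(2R)-1-bromo-3-methylbut-3-en-2-yl]oxy}-2-hydroxy-3-methylbutyl]-7-methoxy-2H-chromen-2-one | C=C(C)[C@H](CBr)OC(C)(C)[C@@H](O)Cc1c(OC)ccc2ccc(=O)oc12 | intermediate
11 | 8-[(2S)-2-hydroxy-3-{[(2S)-1-(7-methoxy-2-oxo-2H-chromen-8-yl)-3-methylbut-3-en-2-yl]oxy}-3-methylbutyl]-7-methoxy-2H-chromen-2-one (CNP0142500.1) | C=C(C)[C@H](Cc1c(OC)ccc2ccc(=O)oc12)OC(C)(C)[C@@H](O)Cc1c(OC)ccc2ccc(=O)oc12 | target

Total step count: 7
Longest linear sequence: 4 steps (steps 4, 5, 6 and 7, from 6 to 11)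

Steps most likely to fail

1. Step 7. The primary radical may rearrange before it is captured, either by 3-exo closure on the isopropenyl group and reopening to the α-alkoxy radical or by 1,5-hydrogen transfer from the carbinol C–H. Capture at the aryl–nickel centre flanked by two ortho oxygens may also be slow, so that hydrodeiodination of 3 and reduction or dimerisation of the alkyl partner take over. Any alkyl–metal species formed directly from the reductant would expel the β-alkoxide. The fallback is a polar Negishi coupling without a free alkyl radical; it sets out from 3 and 10 and comes back to the route at 11. Zinc dust with LiCl in THF should insert into the C–I bond of 3 to give (7-methoxy-2-oxo-2H-chromen-8-yl)zinc iodide F1. F1 would then be coupled with 10 under Pd2(dba)3, tricyclopentylphosphine and N-methylimidazole in THF–NMP at 80 °C (SN2-type oxidative addition of Pd(0) to the primary C–Br bond, transmetalation, reductive elimination). An excess of F1 covers its slow protonolysis by the free hydroxyl.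

2. Step 6. Capture of the activated epoxide by the hindered and inductively deactivated bromo alcohol may lose against the 1,2-hydride shift to the isopropyl ketone (Meinwald rearrangement) or against proton loss to the allylic alcohol, and the bromo alcohol product may cyclise onto its own alkyl bromide during handling. The fallback carries out the two unions in the opposite order; it sets out from 9 and 3 and comes back to the route at 11. The nickel coupling of step 7, applied to 9 and 3, should give (S)-auraptenol F2, the free β-hydroxyl being tolerated. BF3·OEt2-catalysed opening of 5 by F2 would then give 11 directly. F2 is bromine-free and therefore a more nucleophilic allylic alcohol, and its product cannot cyclise onto an alkyl bromide.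

3. Step 5. Facial discrimination may be poor because the isopropenyl and bromomethyl flanks are of similar size, and the labile bromo enone may be lost to conjugate reduction or polymerisation. The fallback replaces asymmetric reduction by resolution through diastereomers; it sets out from 8 and comes back to the route at 10. Luche reduction (NaBH4, CeCl3·7H2O, MeOH, −78 °C) should give racemic 1-bromo-3-methylbut-3-en-2-ol F3 by clean 1,2-reduction. F3 is used in step 6 with enantioenriched 5; the ether 10 and its (2S)-bromo epimer, 8-[(2S)-3-{[(2S)-1-bromo-3-methylbut-3-en-2-yl]oxy}-2-hydroxy-3-methylbutyl]-7-methoxy-2H-chromen-2-one F4, are diastereomers and would be separated by chromatography.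

Further compounds
F1 | step 7 | (7-methoxy-2-oxo-2H-chromen-8-yl)zinc iodide | COc1ccc2ccc(=O)oc2c1[Zn]I
F2 | step 6 | (S)-auraptenol (8-[(2S)-2-hydroxy-3-methylbut-3-en-1-yl]-7-methoxy-2H-chromen-2-one) | C=C(C)[C@H](Cc1c(OC)ccc2ccc(=O)oc12)O
F3 | step 5 | racemic 1-bromo-3-methylbut-3-en-2-ol | C=C(C)C(CBr)O
F4 | step 5 | 8-[(2S)-3-{[(2S)-1-bromo-3-methylbut-3-en-2-yl]oxy}-2-hydroxy-3-methylbutyl]-7-methoxy-2H-chromen-2-one | C=C(C)[C@@H](CBr)OC(C)(C)[C@@H](O)Cc1c(OC)ccc2ccc(=O)oc12
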